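**Plan**
1. Core numbering (3,7-dioxabicyclo[3.3.0]octan-2-one): lactone ring C1–C2(=O)–O3–C4–C5, ether ring C5–C6–O7–C8–C1, guaiacyl ring on C4, catechol ring on C8. The target is (1S,4S,5R,8S), cis-fused, with both aryl groups on the convex face.
2. Enabling feature: in the ether ring C6 is a bare CH2 between O7 and C5, so it can enter as a formaldehyde-level oxocarbenium carbon on O7. In the lactone ring C4 is benzylic to the electron-rich guaiacyl ring and adjacent to C5, so a cation there lies within reach of the C2 ester oxygen.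
3. Retrosynthesis: remove the benzyl and pivaloyl groups; cut C5–C6 and O3–C4 together (Prins closure ended by lactonisation) to an acyclic methoxymethyl ether; cut C1–C8 (aldol) and C4=C5 (Wittig).
4. Forward: the Wittig reaction joins C4=C5, a titanium aldol joins C1–C8, then the ether ring closes first and the lactone ring second in one flask; two deprotections finish.
5. Stereochemistry: C1 and C8 come from an Evans-syn aldol of an (S)-4-benzylthiazolidinethione imide; C5 and C4 are set by these two centres in the cascade (cis fusion enforced by lactonisation, aryl exo).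

Key step: step 7

Assumption: Me3SiOTf is used in slight excess in step 7, so the acetal methoxy group is taken to leave as Me3SiOMe and the ester methyl group as MeOTf.

**Route**

Step 1
Reactants: 1 3,4-dihydroxybenzaldehyde; 2 pivaloyl chloride (2.3 equiv in all)
Product: 3 3,4-bis(pivaloyloxy)benzaldehyde
Conditions: 2 (2.3 equiv), Et3N (3 equiv), DMAP (cat.), CH2Cl2, 0 °C to rt
Reagents that add atoms: pivaloyl chloride (the second equivalent of 2), CC(C)(C)C(=O)Cl
Why: DMAP-catalysed O-acylation consumes one molecule of the acid chloride per phenol, so two equivalents should esterify both hydroxyl groups without touching the aldehyde and make the catechol ring electron-poor for the later cationic step.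

Step 2
Reactants: 4 (2-carboxyethyl)triphenylphosphonium bromide; 5 4-(benzyloxy)-3-methoxybenzaldehyde
Product: 7 (E)-4-[4-(benzyloxy)-3-methoxyphenyl]but-3-enoic acid, via ylide carboxylate 6 (not isolated)
Conditions: NaN(SiMe3)2 (2.1 equiv), THF, 0 °C; then 5, −78 °C to rt; 1 M HCl
Reagents that add atoms: none
Why: Wittig olefination in which the carboxylate-bearing ylide should add to the aromatic aldehyde with the E preference usual for such ylides, leaving the styrene out of conjugation with the acid; a minor Z isomer would be removed by crystallisation.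

Step 3
Reactants: 7 (E)-4-arylbut-3-enoic acid; 8 (S)-4-benzyl-1,3-thiazolidine-2-thione
Product: 9 (4S)-4-benzyl-3-[(E)-4-(4-benzyloxy-3-methoxyphenyl)but-3-enoyl]-1,3-thiazolidine-2-thione
Conditions: DCC, DMAP (cat.), CH2Cl2, 0 °C to rt
Reagents that add atoms: none
Why: Steglich-type carbodiimide coupling is a standard N-acylation of thiazolidinethiones and is mild enough to leave the β,γ-alkene in place.

Step 4
Reactants: 9 N-acyl thiazolidinethione; 3 3,4-bis(pivaloyloxy)benzaldehyde
Product: 11 (4S)-4-benzyl-3-{(2S,3S)-2-[(E)-2-(4-benzyloxy-3-methoxyphenyl)ethenyl]-3-[3,4-bis(pivaloyloxy)phenyl]-3-hydroxypropanoyl}-1,3-thiazolidine-2-thione, via trichlorotitanium Z-enolate 10 (not isolated)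
Conditions: TiCl4 (1.05 equiv), iPr2NEt (1.1 equiv), NMP (1.0 equiv), CH2Cl2, 0 °C; then 3, −78 to 0 °C; aq. NH4Cl
Reagents that add atoms: none
Why: Crimmins titanium aldol in its Evans-syn mode: soft enolisation gives Z-enolate 10 and, with NMP on titanium, the aldehyde should add at the α-carbon through a non-chelated chair (Zimmerman–Traxler) transition state on the face away from the auxiliary benzyl group, setting the 2,3-syn (2S,3S) centres that become C1 and C8.

Step 5
Reactants: 11 aldol adduct
Product: 12 methyl (2S,3S)-2-[(E)-2-(4-benzyloxy-3-methoxyphenyl)ethenyl]-3-[3,4-bis(pivaloyloxy)phenyl]-3-hydroxypropanoate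
Conditions: imidazole, MeOH/CH2Cl2, rt
Reagents that add atoms: methanol, CO
Why: Nucleophilic acyl substitution of the activated thiazolidinethione amide by methanol under imidazole catalysis should occur at room temperature without retro-aldol or α-epimerisation, the hindered aryl pivalates being far slower to exchange.

Step 6
Reactants: 12 syn β-hydroxy ester
Product: 13 methyl (2S,3S)-2-[(E)-2-(4-benzyloxy-3-methoxyphenyl)ethenyl]-3-[3,4-bis(pivaloyloxy)phenyl]-3-(methoxymethoxy)propanoate
Conditions: MOMCl, iPr2NEt, Bu4NI (cat.), CH2Cl2, 0 °C to rt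
Reagents that add atoms: chloromethyl methyl ether, COCCl
Why: O-alkylation of the secondary benzylic alcohol with the chloromethyl ether under a hindered amine base is a standard acetal formation and should leave the acidic α-centre, the styrene and the pivalates untouched.

Step 7
Reactants: 13 methoxymethyl ether
Product: 17 (1S,4S,5R,8S)-4-(4-benzyloxy-3-methoxyphenyl)-8-[3,4-bis(pivaloyloxy)phenyl]-3,7-dioxabicyclo[3.3.0]octan-2-one, via oxocarbenium ion 14 (not isolated), via benzylic cation 15 (not isolated), via methoxylactonium ion 16 (not isolated)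
Conditions: Me3SiOTf (1.5 equiv), 2,6-di-tert-butyl-4-methylpyridine (0.3 equiv), CH2Cl2 (0.02 M), −78 to −20 °C; aq. NaHCO3
Reagents that add atoms: none
Why: Proposed new method: Me3SiOTf silylates the methoxy oxygen of the acetal and expels Me3SiOMe to give the O7=C6 oxocarbenium ion 14, C5 of the (E)-styrene adds to C6 so that the charge arrives at C4 beside the 4-benzyloxy-3-methoxyphenyl ring (15), the C2 ester carbonyl oxygen then bonds to C4 (16), and triflate removes the O-methyl group as MeOTf. The closest known reaction type is the oxonium-Prins cyclisation of aryl-terminated homoallylic oxocarbenium ions to tetrahydrofurans with capture of the benzylic cation by an external nucleophile, joined here to the lactonisation of a γ-cationic ester with loss of its alkyl group that is familiar from halolactonisation of esters. The ether ring closes in a five-membered mode that holds the C6=O7 bond inside the new ring and leaves the alkene outside it (exo with respect to the styrene), and the lactone closes by five-membered attack of the carbonyl oxygen on the cationic C4 placed 1,3 to C2. C5 is set by C1 and C8: the syn aldol relationship becomes trans on the ring and places the C8 aryl and C1 ester pseudo-equatorial in an envelope transition state, the ester oxygen can support the developing charge only when the C4 side chain is cis to it, and a C5 epimer that cannot lactonise can return to 14 by retro-Prins fragmentation; C4 is set by the cis-fused bicycle, which closes with the aryl group on its convex face and can correct itself by reversible ionisation of the C4–O3 bond. The step needs the Prins closure to outrun 2-oxonia-Cope rearrangement, ionisation of C8–O7 and Friedel–Crafts attack of the C8 aryl ring on C4, all of which are slowed by the two pivalates that make that ring electron-poor, while five- over six-membered closure follows from the cation-stabilising aryl group on C4.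

Step 8
Reactants: 17 benzyl ether bis-pivalate of the target
Product: 18 (1S,4S,5R,8S)-4-(4-benzyloxy-3-methoxyphenyl)-8-(3,4-dihydroxyphenyl)-3,7-dioxabicyclo[3.3.0]octan-2-one
Conditions: K2CO3 (3 equiv), degassed MeOH/THF, Ar, 0 °C to rt; then 1 M HCl to pH 3
Reagents that add atoms: none
Why: Base-mediated transesterification of the aryl pivalates is irreversible because phenoxide leaves, whereas any methanolysis of the γ-lactone is reversible and should close again on acidification; the benzyl ether still on the guaiacyl oxygen blocks quinone-methide ionisation at C4 and exclusion of air protects the catecholate.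

Step 9
Reactants: 18 benzyl ether of the target
Product: 19 (1S,4S,5R,8S)-8-(3,4-dihydroxyphenyl)-4-(4-hydroxy-3-methoxyphenyl)-3,7-dioxabicyclo[3.3.0]octan-2-one (target)
Conditions: H2 (1 atm), Pd/C (10% Pd on carbon), EtOAc, rt, stopped when 18 is consumed
Reagents that add atoms: none
Why: Hydrogenolysis of an aryl benzyl ether over Pd/C in a neutral aprotic solvent is expected to be much faster than cleavage of the benzylic C4–O3 and C8–O7 bonds, which normally needs acid or long exposure, so the lactone and all four stereocentres should be kept.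

**Compound list**

1 | 3,4-dihydroxybenzaldehyde | O=Cc1ccc(O)c(O)c1 | starting material
2 | pivaloyl chloride | CC(C)(C)C(=O)Cl | starting material
3 | 3,4-bis(pivaloyloxy)benzaldehyde | O=Cc1ccc(OC(=O)C(C)(C)C)c(OC(=O)C(C)(C)C)c1 | intermediate
4 | (2-carboxyethyl)triphenylphosphonium bromide | OC(=O)CC[P+](c1ccccc1)(c1ccccc1)c1ccccc1.[Br-] | starting material
5 | 4-(benzyloxy)-3-methoxybenzaldehyde | COc1cc(C=O)ccc1OCc1ccccc1 | starting material
6 | sodium 3-(triphenylphosphoranylidene)propanoate (ylide carboxylate) | [Na+].[O-]C(=O)CC=P(c1ccccc1)(c1ccccc1)c1ccccc1 | intermediate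
7 | (E)-4-[4-(benzyloxy)-3-methoxyphenyl]but-3-enoic acid | OC(=O)C/C=C/c1ccc(OCc2ccccc2)c(OC)c1 | intermediate
8 | (S)-4-benzyl-1,3-thiazolidine-2-thione | S=C1N[C@@H](Cc2ccccc2)CS1 | starting material
9 | (4S)-4-benzyl-3-[(E)-4-(4-benzyloxy-3-methoxyphenyl)but-3-enoyl]-1,3-thiazolidine-2-thione | O=C(C/C=C/c1ccc(OCc2ccccc2)c(OC)c1)N1C(=S)SC[C@@H]1Cc1ccccc1 | intermediate
10 | trichlorotitanium (Z)-enolate of 9 (styrene E) | Cl[Ti](Cl)(Cl)O/C(=C\C=C\c1ccc(OCc2ccccc2)c(OC)c1)N1C(=S)SC[C@@H]1Cc1ccccc1 | intermediate
11 | (4S)-4-benzyl-3-{(2S,3S)-2-[(E)-2-(4-benzyloxy-3-methoxyphenyl)ethenyl]-3-[3,4-bis(pivaloyloxy)phenyl]-3-hydroxypropanoyl}-1,3-thiazolidine-2-thione | O=C([C@@H](/C=C/c1ccc(OCc2ccccc2)c(OC)c1)[C@H](O)c1ccc(OC(=O)C(C)(C)C)c(OC(=O)C(C)(C)C)c1)N1C(=S)SC[C@@H]1Cc1ccccc1 | intermediate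
12 | methyl (2S,3S)-2-[(E)-2-(4-benzyloxy-3-methoxyphenyl)ethenyl]-3-[3,4-bis(pivaloyloxy)phenyl]-3-hydroxypropanoate | COC(=O)[C@@H](/C=C/c1ccc(OCc2ccccc2)c(OC)c1)[C@H](O)c1ccc(OC(=O)C(C)(C)C)c(OC(=O)C(C)(C)C)c1 | intermediate
13 | methyl (2S,3S)-2-[(E)-2-(4-benzyloxy-3-methoxyphenyl)ethenyl]-3-[3,4-bis(pivaloyloxy)phenyl]-3-(methoxymethoxy)propanoate | COC(=O)[C@@H](/C=C/c1ccc(OCc2ccccc2)c(OC)c1)[C@H](OCOC)c1ccc(OC(=O)C(C)(C)C)c(OC(=O)C(C)(C)C)c1 | intermediate
14 | O7=C6 oxocarbenium triflate: methyl (2S,3S)-2-[(E)-2-(4-benzyloxy-3-methoxyphenyl)ethenyl]-3-[3,4-bis(pivaloyloxy)phenyl]-3-(methylideneoxonio)propanoate triflate | COC(=O)[C@@H](/C=C/c1ccc(OCc2ccccc2)c(OC)c1)[C@H]([O+]=C)c1ccc(OC(=O)C(C)(C)C)c(OC(=O)C(C)(C)C)c1.[O-]S(=O)(=O)C(F)(F)F | intermediate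
15 | C4 benzylic cation triflate of the 2,3-trans-3,4-cis tetrahydrofuran: methyl 2-[3,4-bis(pivaloyloxy)phenyl]-4-[(4-benzyloxy-3-methoxyphenyl)methyliumyl]tetrahydrofuran-3-carboxylate (ring centres as in 17) | COC(=O)[C@H]1[C@@H]([CH+]c2ccc(OCc3ccccc3)c(OC)c2)CO[C@@H]1c1ccc(OC(=O)C(C)(C)C)c(OC(=O)C(C)(C)C)c1.[O-]S(=O)(=O)C(F)(F)F | intermediate
16 | (1S,4S,5R,8S)-4-(4-benzyloxy-3-methoxyphenyl)-8-[3,4-bis(pivaloyloxy)phenyl]-2-methoxy-3,7-dioxabicyclo[3.3.0]oct-2-en-3-ium triflate (O-methyl lactonium ion) | COc1cc([C@H]2[O+]=C(OC)[C@H]3[C@@H]2CO[C@@H]3c2ccc(OC(=O)C(C)(C)C)c(OC(=O)C(C)(C)C)c2)ccc1OCc1ccccc1.[O-]S(=O)(=O)C(F)(F)F | intermediate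
17 | (1S,4S,5R,8S)-4-(4-benzyloxy-3-methoxyphenyl)-8-[3,4-bis(pivaloyloxy)phenyl]-3,7-dioxabicyclo[3.3.0]octan-2-one | COc1cc([C@H]2OC(=O)[C@H]3[C@@H]2CO[C@@H]3c2ccc(OC(=O)C(C)(C)C)c(OC(=O)C(C)(C)C)c2)ccc1OCc1ccccc1 | intermediate
18 | (1S,4S,5R,8S)-4-(4-benzyloxy-3-methoxyphenyl)-8-(3,4-dihydroxyphenyl)-3,7-dioxabicyclo[3.3.0]octan-2-one | COc1cc([C@H]2OC(=O)[C@H]3[C@@H]2CO[C@@H]3c2ccc(O)c(O)c2)ccc1OCc1ccccc1 | intermediate
19 | (1S,4S,5R,8S)-8-(3,4-dihydroxyphenyl)-4-(4-hydroxy-3-methoxyphenyl)-3,7-dioxabicyclo[3.3.0]octan-2-one | COc1cc([C@H]2OC(=O)[C@H]3[C@@H]2CO[C@@H]3c2ccc(O)c(O)c2)ccc1O | target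

**Count**

Total steps: 9. Longest linear sequence: 8 steps (steps 2 to 9, from 4 and 5 to 19); step 1 is a one-step side branch that joins at step 4.

**Steps most likely to fail**

Step 7. The cation at C4 may be lost by elimination, Friedel–Crafts capture or oligomerisation before the ester closes, or the oxocarbenium ion may be diverted by 2-oxonia-Cope fragmentation.

Step 4. The titanium dienolate may add with poor facial selectivity, react through its γ-carbon, or let the styrene move into conjugation. The fallback sets out from 7 and uses a boron enolate of an oxazolidinone imide. DCC/DMAP coupling of 7 with (S)-4-benzyl-1,3-oxazolidin-2-one should give (4S)-4-benzyl-3-[(E)-4-(4-benzyloxy-3-methoxyphenyl)but-3-enoyl]-1,3-oxazolidin-2-one F1. Bu2BOTf and iPr2NEt in CH2Cl2 at −78 °C would form its dibutylboron (Z)-enolate F2, which is not isolated and would be combined with aldehyde 3 in an Evans boron aldol (−78 to 0 °C, then H2O2 in pH 7 buffer/MeOH). This should give (4S)-4-benzyl-3-{(2S,3S)-2-[(E)-2-(4-benzyloxy-3-methoxyphenyl)ethenyl]-3-[3,4-bis(pivaloyloxy)phenyl]-3-hydroxypropanoyl}-1,3-oxazolidin-2-one F3. Yb(OTf)3-catalysed methanolysis of the imide (MeOH, rt), directed by two-point binding of the imide to the lanthanide, would come back to the route at 12.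

Step 9. Hydrogenolysis may continue into the benzylic C4–O3 bond of the lactone (or C8–O7) once the benzyl ether has gone. The fallback sets out from 18 and replaces reduction by Lewis-acid dealkylation: BCl3 with pentamethylbenzene as benzyl-cation scavenger (CH2Cl2, −78 °C, MeOH quench) should give 19 directly. It makes no further compound (F0).

**Further compounds**

F1 | step 4 | (4S)-4-benzyl-3-[(E)-4-(4-benzyloxy-3-methoxyphenyl)but-3-enoyl]-1,3-oxazolidin-2-one | O=C(C/C=C/c1ccc(OCc2ccccc2)c(OC)c1)N1C(=O)OC[C@@H]1Cc1ccccc1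
F2 | step 4 | dibutylboron (Z)-enolate of F1 | CCCCB(CCCC)O/C(=C\C=C\c1ccc(OCc2ccccc2)c(OC)c1)N1C(=O)OC[C@@H]1Cc1ccccc1
F3 | step 4 | (4S)-4-benzyl-3-{(2S,3S)-2-[(E)-2-(4-benzyloxy-3-methoxyphenyl)ethenyl]-3-[3,4-bis(pivaloyloxy)phenyl]-3-hydroxypropanoyl}-1,3-oxazolidin-2-one | O=C([C@@H](/C=C/c1ccc(OCc2ccccc2)c(OC)c1)[C@H](O)c1ccc(OC(=O)C(C)(C)C)c(OC(=O)C(C)(C)C)c1)N1C(=O)OC[C@@H]1Cc1ccccc1
F0 | step 9 | none | none
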